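(All runs were generated by integration for an exercise, and the scatter is random.)

- If I want the apparent order in coupling partner at 30% conversion of this flask, I write the balance of the partner, because at 0.0855 M it is charged below the 0.114 M of both substrates together, which makes it the limiting reagent.

the same everywhere: coupling partner 0.0855 M; protic impurity 0.0285 M; free catalyst 1.1 mM

|  | left-handed substrate | right-handed substrate | remark |
|---|---|---|---|
| teal | 0.057 M | 0.057 M | the very flask that is asked about, followed so far |
| ochre | 0.038 M | 0.038 M | run made earlier |
| flask | 0.057 M | 0.057 M |  |

teal run (percent of the left-handed substrate and right-handed substrate together charged)

| time / s | left-handed product / % |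
|---|---|
| 10.0 | 0.2 |
| 12.0 | 0.4 |
| 20.0 | 0.8 |
| 25.0 | 0.5 |
| 40.0 | 1.2 |
| 60.0 | 1.4 |
| 90.0 | 2.2 |

ochre run (percent of the left-handed substrate and right-handed substrate together charged)

| time / min | left-handed product / % |
|---|---|
| 0.667 | 1.7 |
| 1.00 | 0.9 |
| 1.33 | 2.2 |
| 2.50 | 3.2 |
| 3.00 | 4.1 |
| 5.00 | 7.5 |
| 8.00 | 10.3 |

(readings scatter by 0.5 percentage points)

- free catalyst is single-handed; left-handed substrate and right-handed substrate are mirror images of each other, charged as a racemate, each of them at the stated concentration
- steps that have been proposed: coupling partner + protic impurity -> quenched reagent; coupling partner + free catalyst + left-handed substrate -> free catalyst + left-handed product; coupling partner + free catalyst + right-handed substrate -> free catalyst + right-handed product; free catalyst -> spent catalyst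
- no earlier run changes the charge of coupling partner; that part of a forecast is a guess

* apparent order in coupling partner when 30% of the left-handed substrate and right-handed substrate together are converted (percent change of the rate of making left-handed product for one percent more coupling partner charged)

- Each product takes one partner, so 30% conversion costs 0.0342 M of it.
- The proposed steps are first order in partner, and I take the substrate at fixed conversion as unmoved by the partner charge. The order therefore follows the partner's response, which I measure as the partner leverage: the charge of partner divided by the partner left at that conversion, with the quench held as a fixed amount.
- For the upper bound of this partner term, the impurity takes its whole 0.0285 M. That leaves 0.0228 M and a leverage of 3.75.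
- For the lower bound, the impurity takes nothing, and the leverage is 1.67.
- I leave the bracket as it stands: the last ochre reading, 10.3% left-handed product at 8.00 min, stands below 30%. I commit to the bracket, with any catalyst term on top of it, its size unread.
- The forecast says 4.3, above my upper bound for the partner term, on the ground that “Catalyst decay would add to this”.
- The flask gives 4.0, within tolerance of the forecast.

    coupling partner + protic impurity → quenched reagent (k = 0.00950 /M/s)
    coupling partner + free catalyst + left-handed substrate → free catalyst + left-handed product (k = 5.40 /M²/s)
    coupling partner + free catalyst + right-handed substrate → free catalyst + right-handed product (k = 0.280 /M²/s)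
    free catalyst → spent catalyst (k = 1.10 × 10⁻⁴ /s)

- In this flask at 7.30 min, the coupling partner has a half-life of 43 min by the step making left-handed product and 58 min by the quench, so the product step is the faster drain, but the quench runs alongside it, and 48% of the protic impurity still stands at 20.0 min. At 30% conversion of this flask, reached at 57.1 min with 68.6% of the catalyst free, the leverage of 3.75 sits below the order of 4.0.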